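## The problem

Compound 23 is an achiral, fully aromatic bis-benzophenone in which four benzene rings are joined in a row: ring A–C(=O)–ring B–CH2–ring C–C(=O)–ring D. Rings B and C are both 5-methoxyresorcinol units that carry their ketone on the carbon between the two hydroxyls and the methylene bridge on a carbon between a hydroxyl and the methoxyl. Rings A and D share the orsellinic pattern, but ring D has its ortho oxygen methylated, so the two halves cannot come from one monomer. There is no stereocentre; the difficulty is regiochemistry and crowding, because each carbonyl lies between four ortho substituents and the phloroglucinol-type rings offer several nucleophilic carbons of similar reactivity. Seven phenols must end free beside three methyl ethers, one of them ortho to a carbonyl, which rules out Lewis-acid dealkylation at the end and points to benzyl ethers and hydrogenolysis. The sensitive elements are the electron-rich diarylmethane (acid-induced cleavage and scrambling), the electron-rich benzylic alcohols met on the way (ready ionisation and self-condensation) and the polyhydroxybenzophenones themselves (oxidation, xanthone closure under hot base). The enabling feature lies at the ring C/ring D ketone: the methyl group of ring D and the ring C hydroxyl on the carbon between the ketone-bearing and the bridge-bearing carbons are both ortho to that carbonyl. The methyl carbon and that oxygen can therefore be read as the two ends of a cleaved benzyl aryl ether; joining them turns the hindered ketone into the carbonyl of a seven-membered dibenzo[b,e]oxepin-11(6H)-one, which an intramolecular acylation can close and hydrogenolysis can open again.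

## Retrosynthesis

**23 back to 22.** No skeletal bond is cut. The ring C hydroxyl that is ortho to both bridge and ketone is joined in thought to the ring D methyl carbon, and the four phenols of rings A, C and D that need masking are written as benzyl ethers; the two ring B hydroxyls stay free. This gives the dibenzoxepinone 22. Catalytic hydrogenolysis is preferred to acid- or nucleophile-based unmasking because it leaves the three methyl ethers untouched and cleaves all five benzylic C–O bonds in one operation. The forward step must do this without reducing the two diaryl ketones.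

**22 back to 13 and 21.** The bond between the bridge carbon and ring B is cut, giving two halves of similar size: the benzylic alcohol 13 (rings C and D, ketone in place) and the benzophenone 21 (rings A and B). A cut on the other side of the bridge would ask ring C to react as a nucleophile at one of three similar carbons. As chosen, the bridge carbon is already fixed on ring C (it is the formyl carbon of the purchased aldehyde 5), and ring B of 21 offers two carbons that are equivalent by symmetry. The forward reaction is a Friedel–Crafts benzylation of a phenol; it has to stop after one benzylation and prefer ring B of 21 over every other arene present.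

**13 back to 12.** A change of oxidation level only: the benzylic alcohol comes from aldehyde 12 by hydride reduction, which must leave the oxepinone ketone alone.

**12 back to 10.** This is the strategic cut: the bond from ring C to the ketone carbon, which also opens the seven-membered ring. Precursor 10 is a ring D benzoic acid linked through its ortho benzylic carbon to the ring C oxygen.
- Against its neighbours: an intermolecular acylation of a ring C ether by a ring D acid would have to form a ketone with four ortho substituents and choose between two ring C carbons. Addition of a ring C aryl-metal to a ring D aldehyde would need a regiodefined metalation beside a formyl group.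
- In 10 the tether can deliver the acyl carbon to one ring carbon only, since the other ortho position bears the formyl group, and a crowded bimolecular event becomes a ring closure.
- The closure is placed before the union with 21. The acylium ion then meets one nucleophilic arene and not four, the acid-labile diarylmethane never sees the acylation medium, and the new ketone lowers the nucleophilicity of ring C for the later benzylation.
- The price is that ring C of 10 carries a deactivating formyl group, which the forward step must overcome.

**10 back to 4 and 6.** Acid 10 comes from its methyl ester 9, and 9 from pivalate 7 by exchange of the ring D acyl protecting group for benzyl. Cutting the O–CH2 bond of the tether in 7 gives phenol 6 and benzylic bromide 4, to be joined by Williamson etherification. 6 is the 4-O-benzyl ether of aldehyde 5. 4 comes from methyl orsellinate 1 through 2 and 3. The ring D para oxygen is carried as a pivalate at this stage, because the radical bromination that makes 4 needs a ring that is not too electron-rich and a protecting group without benzylic hydrogens.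

**21 back to 15 and 17.** The ring A/ring B ketone is cut at its bond to ring B. In the forward sense the aryllithium 18, made by directed metalation of the bis-MOM ether 17 between its two acetal oxygens, adds to aldehyde 15; oxidation of carbinol 19 gives ketone 20, and acid removes the MOM groups to give 21. A Friedel–Crafts acylation of 5-methoxyresorcinol 16 was set aside because it is hindered and favours the carbon between hydroxyl and methoxyl. 17 is made from 16, and 15 from orsellinaldehyde 14.

## Roads not taken

**Alternative 1:** Ring A is cut across two of its ring bonds and traced back to a cyclohexane-1,3-dione.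
- Forward key step: the ring B aryl diketone 1-[2,6-bis(benzyloxy)-4-methoxyphenyl]butane-1,3-dione A1 would add through its central carbon to ethyl crotonate A2 (Michael addition). Its terminal methyl ketone would then close on the ester under alkoxide (Claisen condensation) to give the 4-aroyl-5-methylcyclohexane-1,3-dione A3, which would be dehydrogenated to the orsellinoyl ring.
- Merits: the crowded ring A/ring B ketone is never made by joining two arenes, and the methyl group and both oxygens of ring A are placed by the annulation.
- Weak points: aromatising a benzyl-protected triketone is delicate (halogen or quinone oxidants on an electron-rich substrate, or palladium dehydrogenation that endangers benzyl ethers). The Michael addition at the doubly activated carbon of a di-ortho-substituted aryl diketone is sterically loaded. The route also solves only the easier of the two ketones and is silent on the bridge and on the ring C/ring D ketone.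
- Comparison: it avoids the organolithium chemistry of steps 12 and 13 and any question of metalation regiochemistry, and in that respect it is the safer road. The chosen plan sets against this that 21 is reached in four steps from 16 and one from 14, from intact aromatic building blocks and without a late aromatisation.

**Alternative 2:** Ring B is cut between its acyl-bearing carbon and a neighbouring hydroxyl-bearing carbon and unfolded into a polyketide chain masked as a pyrone.
- Forward key step: the pyrone 6-{2-[2,4-bis(benzyloxy)-6-methylphenyl]-2-oxoethyl}-4-hydroxy-2H-pyran-2-one A4 would be opened by Mg(OMe)2 A5 to the triketo ester A6. The methylene next to the aryl ketone would then attack the ester carbon (Claisen condensation) to give [2,4-bis(benzyloxy)-6-methylphenyl](2,4,6-trihydroxyphenyl)methanone A7.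
- Merits: the acyl group is born between two hydroxyls, so the regiochemistry of ring B is as secure as in the chosen route; the conditions are mild and the logic is biomimetic.
- Weak points: the chain must fold in the Claisen and not the aldol mode, which depends on metal templating. A4 needs several steps from a ring A ester. A7 still needs selective methylation of its one unchelated hydroxyl. Again only the 21 half is addressed.
- Comparison: it equals the chosen route in regiocontrol and uses gentler reagents, but it is longer. The chosen plan's counterweight is that the methyl ether is bought with 16 and the ketone is set by one metalation/addition and one oxidation.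

**Alternative 3:** Ring C is cut into a four-carbon cyclobutenone and a two-carbon alkyne (Danheiser benzannulation).
- Forward key step: the 3-methoxycyclobutenone A8, bearing the ring A–ring B benzyl unit on its saturated carbon, would be heated with (triisopropylsilyloxy)acetylene A9. It would open to a vinylketene and add the alkyne; 4π opening and 6π closure would then give phenol A10 with bridge, methoxyl, silyl ether and free hydroxyl in a defined pattern.
- Merits: the bridge is installed without any cationic benzylation, so the over-alkylation and self-condensation questions of step 15 do not arise. The three ring C oxygens emerge differentiated, with exactly the hydroxyl free that a tether needs. In both respects this road is better than the chosen one.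
- Weak points: A8 must carry a complete benzophenone through cyclobutenone synthesis and thermolysis, and the sequence is linear. A10 still lacks the ring C/ring D ketone, so a tethered acylation would have to follow on a substrate containing the acid-sensitive diarylmethane and three further nucleophilic rings.
- Comparison: the chosen plan obtains the same ring C pattern by buying 5, whose formyl carbon becomes the bridge and whose oxygens are already distinguished. It reaches 6 in one step and stays convergent. In exchange it accepts the chemoselectivity burden of step 15.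

Key step: step 8

Remark on the chemistry: aldehydes 5 and 14 are treated as purchasable; 23 has no stereocentre, and the only stereocentre on the route (carbinol 19, racemic) is removed in step 13.

## Route

Step 1
Reactants: 1 methyl orsellinate (methyl 2,4-dihydroxy-6-methylbenzoate)
Product: 2 methyl 4-(2,2-dimethylpropanoyloxy)-2-hydroxy-6-methylbenzoate
Conditions: PivCl (1.05 equiv), Et3N, CH2Cl2, 0 °C
Reagents that add atoms: pivaloyl chloride, CC(C)(C)C(Cl)=O
Why: Selective O-acylation of the 4-hydroxyl; the 2-hydroxyl is hydrogen-bonded to and flanked by the ester, so one equivalent of acid chloride should esterify O-4 only. An acyloxy group is chosen because, unlike a benzyloxy group, it neither activates the ring toward bromination nor offers abstractable benzylic hydrogens in step 3.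

Step 2
Reactants: 2 methyl 4-(2,2-dimethylpropanoyloxy)-2-hydroxy-6-methylbenzoate
Product: 3 methyl 4-(2,2-dimethylpropanoyloxy)-2-methoxy-6-methylbenzoate
Conditions: MeI, K2CO3, acetone, reflux
Reagents that add atoms: iodomethane, CI
Why: Williamson methylation of the chelated 2-hydroxyl; the hindered aryl pivalate should survive anhydrous carbonate.

Step 3
Reactants: 3 methyl 4-(2,2-dimethylpropanoyloxy)-2-methoxy-6-methylbenzoate
Product: 4 methyl 2-(bromomethyl)-4-(2,2-dimethylpropanoyloxy)-6-methoxybenzoate
Conditions: NBS (1.05 equiv), AIBN (cat.), PhCF3, 85 °C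
Reagents that add atoms: N-bromosuccinimide, O=C1CCC(=O)N1Br
Why: Wohl–Ziegler bromination of the ortho-methyl group by a radical chain. With one alkoxy donor and one acyloxy group the ring resembles methyl 2-methoxy-6-methylbenzoate, a standard substrate for this reaction, so ionic ring bromination should stay minor in a non-polar solvent.

Step 4
Reactants: 5 2,4-dihydroxy-6-methoxybenzaldehyde
Product: 6 4-(benzyloxy)-2-hydroxy-6-methoxybenzaldehyde
Conditions: BnBr (1.0 equiv), K2CO3, acetone, rt to 40 °C
Reagents that add atoms: benzyl bromide, BrCc1ccccc1
Why: Regioselective Williamson benzylation of the 4-hydroxyl, which is para to the formyl group, the more acidic and not chelated; the 2-hydroxyl stays locked in its hydrogen bond to the aldehyde.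

Step 5
Reactants: 4 methyl 2-(bromomethyl)-4-(2,2-dimethylpropanoyloxy)-6-methoxybenzoate; 6 4-(benzyloxy)-2-hydroxy-6-methoxybenzaldehyde
Product: 7 methyl 2-{[5-(benzyloxy)-2-formyl-3-methoxyphenoxy]methyl}-4-(2,2-dimethylpropanoyloxy)-6-methoxybenzoate
Conditions: K2CO3, DMF, rt
Reagents that add atoms: none
Why: Williamson ether synthesis: the phenoxide of 6 displaces the primary benzylic bromide of 4 (SN2), installing the tether between the ring C oxygen and the future ring D methyl carbon. Room temperature keeps 4 from lactonising to a phthalide and keeps acyl transfer from the hindered pivalate slow.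

Step 6
Reactants: 7 methyl 2-{[5-(benzyloxy)-2-formyl-3-methoxyphenoxy]methyl}-4-(2,2-dimethylpropanoyloxy)-6-methoxybenzoate
Product: 9 methyl 4-(benzyloxy)-2-{[5-(benzyloxy)-2-formyl-3-methoxyphenoxy]methyl}-6-methoxybenzoate, via ring D phenol 8 (not isolated)
Conditions: NaOMe (1.1 equiv), MeOH/THF, 0 °C to rt; evaporate; BnBr, DMF, rt
Reagents that add atoms: benzyl bromide, BrCc1ccccc1
Why: Methoxide cleaves the aryl pivalate by transesterification while the di-ortho-substituted methyl benzoate is inert; the liberated sodium phenoxide is benzylated in the same flask (Williamson). This exchanges the bromination-compatible acyl group for one that leaves in the final hydrogenolysis.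

Step 7
Reactants: 9 methyl 4-(benzyloxy)-2-{[5-(benzyloxy)-2-formyl-3-methoxyphenoxy]methyl}-6-methoxybenzoate
Product: 10 4-(benzyloxy)-2-{[5-(benzyloxy)-2-formyl-3-methoxyphenoxy]methyl}-6-methoxybenzoic acid
Conditions: KOH, DMSO/H2O, 80 °C; then 1 M HCl, 0 °C
Reagents that add atoms: potassium hydroxide (its oxygen becomes a carboxyl oxygen), [K+].[OH-]
Why: Saponification of a 2,6-disubstituted methyl benzoate needs forcing hydroxide in a dipolar solvent. The formyl group is not enolisable and, as a 2,4,6-trioxygenated benzaldehyde, is a poor Cannizzaro substrate; the benzyl ethers and the tether are base-stable.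

Step 8
Reactants: 10 4-(benzyloxy)-2-{[5-(benzyloxy)-2-formyl-3-methoxyphenoxy]methyl}-6-methoxybenzoic acid
Product: 12 1,8-bis(benzyloxy)-3,10-dimethoxy-11-oxo-6,11-dihydrodibenzo[b,e]oxepine-4-carbaldehyde, via mixed anhydride 11 (not isolated)
Conditions: TFAA (3–5 equiv), CH2Cl2 (high dilution), 0 °C to rt; then aq. NaHCO3
Reagents that add atoms: none
Why: Trifluoroacetic anhydride converts the acid into mixed anhydride 11, which ionises (helped by the ortho and para alkoxy groups of ring D) to an aroyl cation; this attacks ring C at the only unsubstituted carbon ortho to the tether oxygen, and loss of a proton from the arenium ion gives the diaryl ketone. The closest known reaction type is the anhydride- or polyphosphoric-acid-mediated cyclisation of 2-(aryloxymethyl)benzoic acids to dibenzo[b,e]oxepin-11(6H)-ones. The seven-membered ring closes by attack of an arene carbon on the exocyclic acylium carbon, formally a 7-exo-dig closure (7-exo-trig if the anhydride carbonyl itself is attacked). No stereocentre is formed. The step needs regioselectivity on ring C and preference for ring closure over intermolecular acylation: the tether can deliver the acyl carbon only to a carbon ortho to the ether oxygen, the other ortho carbon carries the formyl group, the carbon para to the tether oxygen is out of reach, and dilution disfavours bimolecular events. The attacked carbon is ortho to two ether oxygens and para to the methoxyl, which should outweigh the meta formyl group. Intramolecular delivery is what makes a ketone with four ortho substituents accessible under such mild conditions.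

Step 9
Reactants: 12 1,8-bis(benzyloxy)-3,10-dimethoxy-11-oxo-6,11-dihydrodibenzo[b,e]oxepine-4-carbaldehyde
Product: 13 1,8-bis(benzyloxy)-4-(hydroxymethyl)-3,10-dimethoxydibenzo[b,e]oxepin-11(6H)-one
Conditions: NaBH4, THF/MeOH, −10 to 0 °C; aq. NaHCO3 work-up
Reagents that add atoms: none
Why: Chemoselective hydride reduction: the aldehyde is far more accessible than the diaryl ketone, which is flanked by two ortho oxygens and deactivated as a doubly vinylogous ester. Neutral work-up protects the ionisable benzylic alcohol; no stereocentre arises.

Step 10
Reactants: 14 orsellinaldehyde (2,4-dihydroxy-6-methylbenzaldehyde)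
Product: 15 2,4-bis(benzyloxy)-6-methylbenzaldehyde
Conditions: BnBr (2.3 equiv), K2CO3, DMF, 60 °C
Reagents that add atoms: benzyl bromide, BrCc1ccccc1
Why: Exhaustive Williamson benzylation; the chelated 2-hydroxyl needs DMF and warming.

Step 11
Reactants: 16 5-methoxyresorcinol (5-methoxybenzene-1,3-diol)
Product: 17 1-methoxy-3,5-bis(methoxymethoxy)benzene
Conditions: MOMCl, i-Pr2NEt, CH2Cl2, 0 °C to rt
Reagents that add atoms: chloromethyl methyl ether, COCCl
Why: Acetal protection of both phenols; MOM groups direct the lithiation of step 12 and are later removed by acid without touching benzyl ethers.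

Step 12
Reactants: 17 1-methoxy-3,5-bis(methoxymethoxy)benzene; 15 2,4-bis(benzyloxy)-6-methylbenzaldehyde
Product: 19 rac-[2,4-bis(benzyloxy)-6-methylphenyl][4-methoxy-2,6-bis(methoxymethoxy)phenyl]methanol, via aryllithium 18 (not isolated)
Conditions: n-BuLi, THF, 0 °C; then 15, −78 to 0 °C; aq. NH4Cl
Reagents that add atoms: none
Why: Directed ortho-metalation: the carbon between the two MOM ethers is deprotonated in preference to those flanked by one MOM and the weaker methoxy director, and aryllithium 18 adds to the aldehyde faster than it can deprotonate the ortho-methyl group. The carbinol stereocentre forms as a racemate and is destroyed in step 13.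

Step 13
Reactants: 19 rac-[2,4-bis(benzyloxy)-6-methylphenyl][4-methoxy-2,6-bis(methoxymethoxy)phenyl]methanol
Product: 20 [2,4-bis(benzyloxy)-6-methylphenyl][4-methoxy-2,6-bis(methoxymethoxy)phenyl]methanone
Conditions: Dess–Martin periodinane, NaHCO3, CH2Cl2, 0 °C to rt
Reagents that add atoms: none
Why: Dess–Martin oxidation of the hindered benzhydrol under buffered conditions, which avoids ionising the electron-rich diarylcarbinol. Addition followed by oxidation sidesteps a hindered intermolecular Friedel–Crafts acylation and its regiochemistry.

Step 14
Reactants: 20 [2,4-bis(benzyloxy)-6-methylphenyl][4-methoxy-2,6-bis(methoxymethoxy)phenyl]methanone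
Product: 21 [2,4-bis(benzyloxy)-6-methylphenyl](2,6-dihydroxy-4-methoxyphenyl)methanone
Conditions: 3 M HCl, MeOH/THF, 50 °C
Reagents that add atoms: none
Why: Acid-catalysed transacetalisation removes both MOM groups; aryl benzyl ethers, the methyl ether and the ketone are stable under these conditions.

Step 15
Reactants: 13 1,8-bis(benzyloxy)-4-(hydroxymethyl)-3,10-dimethoxydibenzo[b,e]oxepin-11(6H)-one; 21 [2,4-bis(benzyloxy)-6-methylphenyl](2,6-dihydroxy-4-methoxyphenyl)methanone
Product: 22 4-({3-[2,4-bis(benzyloxy)-6-methylbenzoyl]-2,4-dihydroxy-6-methoxyphenyl}methyl)-1,8-bis(benzyloxy)-3,10-dimethoxydibenzo[b,e]oxepin-11(6H)-one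
Conditions: BF3·OEt2 (cat.), CH2Cl2/dioxane, −20 to 0 °C; 21 in excess (about 2 equiv), 13 added slowly
Reagents that add atoms: none
Why: Lewis-acid-catalysed Friedel–Crafts benzylation of a phenol by an electron-rich benzylic alcohol, as in C-benzylations of acylphloroglucinols: 13 ionises to a 2,4,6-trioxygenated benzylic cation that attacks ring B of 21 at one of its two equivalent free carbons. Ring B, with two free hydroxyls, is the most nucleophilic arene present (ring A is a bis-ether, ring C of 13 a tris-ether carrying a ketone). An excess of 21 limits double benzylation, and any O-benzylated product re-ionises under the acid.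

Step 16
Reactants: 22 4-({3-[2,4-bis(benzyloxy)-6-methylbenzoyl]-2,4-dihydroxy-6-methoxyphenyl}methyl)-1,8-bis(benzyloxy)-3,10-dimethoxydibenzo[b,e]oxepin-11(6H)-one
Product: 23 (2,4-dihydroxy-6-methylphenyl)[2,6-dihydroxy-3-{[2,4-dihydroxy-3-(4-hydroxy-2-methoxy-6-methylbenzoyl)-6-methoxyphenyl]methyl}-4-methoxyphenyl]methanone
Conditions: H2 (1–3 atm), Pd(OH)2 on carbon, EtOAc/MeOH, rt
Reagents that add atoms: none
Why: Catalytic hydrogenolysis should cleave the four aryl benzyl ethers and the benzylic C–O bond of the oxepinone, itself a benzyl aryl ether whose leaving phenoxide is ortho to the ketone; this returns the ring D methyl group and the ring C hydroxyl. Methyl ethers, the diarylmethane and the hindered, hydrogen-bonded diaryl ketones are expected to persist.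

## Compound list

1 | methyl orsellinate (methyl 2,4-dihydroxy-6-methylbenzoate) | COC(=O)c1c(C)cc(O)cc1O | starting material
2 | methyl 4-(2,2-dimethylpropanoyloxy)-2-hydroxy-6-methylbenzoate | COC(=O)c1c(C)cc(OC(=O)C(C)(C)C)cc1O | intermediate
3 | methyl 4-(2,2-dimethylpropanoyloxy)-2-methoxy-6-methylbenzoate | COC(=O)c1c(C)cc(OC(=O)C(C)(C)C)cc1OC | intermediate
4 | methyl 2-(bromomethyl)-4-(2,2-dimethylpropanoyloxy)-6-methoxybenzoate | COC(=O)c1c(CBr)cc(OC(=O)C(C)(C)C)cc1OC | intermediate
5 | 2,4-dihydroxy-6-methoxybenzaldehyde | COc1cc(O)cc(O)c1C=O | starting material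
6 | 4-(benzyloxy)-2-hydroxy-6-methoxybenzaldehyde | COc1cc(OCc2ccccc2)cc(O)c1C=O | intermediate
7 | methyl 2-{[5-(benzyloxy)-2-formyl-3-methoxyphenoxy]methyl}-4-(2,2-dimethylpropanoyloxy)-6-methoxybenzoate | COC(=O)c1c(COc2cc(OCc3ccccc3)cc(OC)c2C=O)cc(OC(=O)C(C)(C)C)cc1OC | intermediate
8 | methyl 2-{[5-(benzyloxy)-2-formyl-3-methoxyphenoxy]methyl}-4-hydroxy-6-methoxybenzoate (sodium salt in the flask) | COC(=O)c1c(COc2cc(OCc3ccccc3)cc(OC)c2C=O)cc(O)cc1OC | intermediate (not isolated)
9 | methyl 4-(benzyloxy)-2-{[5-(benzyloxy)-2-formyl-3-methoxyphenoxy]methyl}-6-methoxybenzoate | COC(=O)c1c(COc2cc(OCc3ccccc3)cc(OC)c2C=O)cc(OCc2ccccc2)cc1OC | intermediate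
10 | 4-(benzyloxy)-2-{[5-(benzyloxy)-2-formyl-3-methoxyphenoxy]methyl}-6-methoxybenzoic acid | OC(=O)c1c(COc2cc(OCc3ccccc3)cc(OC)c2C=O)cc(OCc2ccccc2)cc1OC | intermediate
11 | 4-(benzyloxy)-2-{[5-(benzyloxy)-2-formyl-3-methoxyphenoxy]methyl}-6-methoxybenzoic trifluoroacetic anhydride | O=C(OC(=O)C(F)(F)F)c1c(COc2cc(OCc3ccccc3)cc(OC)c2C=O)cc(OCc2ccccc2)cc1OC | intermediate (not isolated)
12 | 1,8-bis(benzyloxy)-3,10-dimethoxy-11-oxo-6,11-dihydrodibenzo[b,e]oxepine-4-carbaldehyde | O=Cc1c(OC)cc(OCc2ccccc2)c2c1OCc1cc(OCc3ccccc3)cc(OC)c1C2=O | intermediate
13 | 1,8-bis(benzyloxy)-4-(hydroxymethyl)-3,10-dimethoxydibenzo[b,e]oxepin-11(6H)-one | OCc1c(OC)cc(OCc2ccccc2)c2c1OCc1cc(OCc3ccccc3)cc(OC)c1C2=O | intermediate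
14 | orsellinaldehyde (2,4-dihydroxy-6-methylbenzaldehyde) | Cc1cc(O)cc(O)c1C=O | starting material
15 | 2,4-bis(benzyloxy)-6-methylbenzaldehyde | Cc1cc(OCc2ccccc2)cc(OCc2ccccc2)c1C=O | intermediate
16 | 5-methoxyresorcinol (5-methoxybenzene-1,3-diol) | COc1cc(O)cc(O)c1 | starting material
17 | 1-methoxy-3,5-bis(methoxymethoxy)benzene | COCOc1cc(OC)cc(OCOC)c1 | intermediate
18 | [4-methoxy-2,6-bis(methoxymethoxy)phenyl]lithium | [Li]c1c(OCOC)cc(OC)cc1OCOC | intermediate (not isolated)
19 | rac-[2,4-bis(benzyloxy)-6-methylphenyl][4-methoxy-2,6-bis(methoxymethoxy)phenyl]methanol (racemate) | COCOc1cc(OC)cc(OCOC)c1C(O)c1c(C)cc(OCc2ccccc2)cc1OCc1ccccc1 | intermediate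
20 | [2,4-bis(benzyloxy)-6-methylphenyl][4-methoxy-2,6-bis(methoxymethoxy)phenyl]methanone | COCOc1cc(OC)cc(OCOC)c1C(=O)c1c(C)cc(OCc2ccccc2)cc1OCc1ccccc1 | intermediate
21 | [2,4-bis(benzyloxy)-6-methylphenyl](2,6-dihydroxy-4-methoxyphenyl)methanone | COc1cc(O)c(C(=O)c2c(C)cc(OCc3ccccc3)cc2OCc2ccccc2)c(O)c1 | intermediate
22 | 4-({3-[2,4-bis(benzyloxy)-6-methylbenzoyl]-2,4-dihydroxy-6-methoxyphenyl}methyl)-1,8-bis(benzyloxy)-3,10-dimethoxydibenzo[b,e]oxepin-11(6H)-one | COc1cc(O)c(C(=O)c2c(C)cc(OCc3ccccc3)cc2OCc2ccccc2)c(O)c1Cc1c(OC)cc(OCc2ccccc2)c2c1OCc1cc(OCc3ccccc3)cc(OC)c1C2=O | intermediate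
23 | (2,4-dihydroxy-6-methylphenyl)[2,6-dihydroxy-3-{[2,4-dihydroxy-3-(4-hydroxy-2-methoxy-6-methylbenzoyl)-6-methoxyphenyl]methyl}-4-methoxyphenyl]methanone | COc1cc(O)c(C(=O)c2c(C)cc(O)cc2O)c(O)c1Cc1c(OC)cc(O)c(C(=O)c2c(C)cc(O)cc2OC)c1O | target

## Step count and least certain steps

Total step count: 16. Longest linear sequence: 10 steps (steps 1, 2, 3, 5, 6, 7, 8, 9, 15 and 16, from 1).

**Step 8 (key step).**
- Risk: the formyl group lowers the nucleophilicity of ring C, so ring closure may be slow. Intermolecular acylation could then compete, as could loss of the tether, in which the activated carboxyl attacks its own benzylic carbon and expels the ring C phenol to form a phthalide.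
- Fallback (sets out from 9, returns at 23): the ring is closed after the fragment union, so that ring C carries an electron-releasing benzyl substituent in place of the formyl group.
  - Reduction of 9 with NaBH4 should give the benzylic alcohol methyl 4-(benzyloxy)-2-{[5-(benzyloxy)-2-(hydroxymethyl)-3-methoxyphenoxy]methyl}-6-methoxybenzoate F1.
  - BF3·OEt2-catalysed benzylation of 21 (in excess) with F1 should give the diarylmethane ester F2.
  - Benzylation of the two ring B hydroxyls (BnBr, K2CO3, DMF) should give the hexabenzyl ester F3.
  - Saponification (KOH, aqueous DMSO) should give the acid F4.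
  - Trifluoroacetic anhydride should close the hexabenzyl oxepinone F5.
  - Hydrogenolysis of six benzyl ethers and the ring ether should give 23.
- This order is held in reserve because ring C of F1 lacks an acyl group and is the most nucleophilic arene in the benzylation, and because the diarylmethane must then survive the acylation medium.

**Step 15.**
- Risk: a second benzylation at the remaining free carbon of ring B, or capture of the benzylic cation by ring C of another molecule of 13. Both rings are acylphloroglucinol derivatives and the selectivity rests only on free hydroxyl versus ether.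
- Fallback (sets out from 21, returns at 23): one of the two equivalent ring B carbons is blocked first.
  - NBS (one equivalent, CH2Cl2, low temperature) should give the monobromide [2,4-bis(benzyloxy)-6-methylphenyl](3-bromo-2,6-dihydroxy-4-methoxyphenyl)methanone F6.
  - Benzylation with 13 as in step 15 can then occur only once and should give the bromo diarylmethane F7.
  - Hydrogenolysis over Pd/C with NaOAc should remove the bromine together with the benzyl groups and the ring ether and give 23.

**Step 16.**
- Risk: incomplete cleavage of the ring benzylic C–O bond, which the seven-membered ring may hold in poor alignment with the ring D π-system. Forcing the conditions could instead reduce a diaryl ketone.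
- Fallback (sets out from 22, returns at 23): the benzylic C–O bonds are cut by nucleophilic displacement in place of hydrogenolysis.
  - Iodotrimethylsilane generated from TMSCl and NaI in MeCN at 0 °C to rt should cleave the four benzyl ethers and open the ring ether at its benzylic carbon; aryl methyl ethers react far more slowly. This gives, as silyl ethers in the flask, the iodomethyl analogue of the target, (2,4-dihydroxy-6-methylphenyl)[2,6-dihydroxy-3-({2,4-dihydroxy-3-[4-hydroxy-2-(iodomethyl)-6-methoxybenzoyl]-6-methoxyphenyl}methyl)-4-methoxyphenyl]methanone F8.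
  - Zn dust in AcOH should then reduce the benzylic iodide to the methyl group, and aqueous work-up frees the phenols to give 23.

**Step 7.**
- Risk: slow hydrolysis of the di-ortho-substituted ester, so that prolonged hot hydroxide begins to attack the formyl group (disproportionation of the Cannizzaro kind).
- Fallback (sets out from 9, returns at 10): the ester is cleaved at its methyl carbon instead of its carbonyl carbon. LiSPr (from propane-1-thiol and n-BuLi) in HMPA at rt demethylates hindered methyl esters by SN2 displacement, which does not depend on access to the carbonyl and returns the aldehyde unchanged after work-up. No new compound arises.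

## Further compounds

F1 | step 8 | methyl 4-(benzyloxy)-2-{[5-(benzyloxy)-2-(hydroxymethyl)-3-methoxyphenoxy]methyl}-6-methoxybenzoate | COC(=O)c1c(COc2cc(OCc3ccccc3)cc(OC)c2CO)cc(OCc2ccccc2)cc1OC
F2 | step 8 | methyl 4-(benzyloxy)-2-{[5-(benzyloxy)-2-({3-[2,4-bis(benzyloxy)-6-methylbenzoyl]-2,4-dihydroxy-6-methoxyphenyl}methyl)-3-methoxyphenoxy]methyl}-6-methoxybenzoate | COc1cc(O)c(C(=O)c2c(C)cc(OCc3ccccc3)cc2OCc2ccccc2)c(O)c1Cc1c(OC)cc(OCc2ccccc2)cc1OCc1cc(OCc2ccccc2)cc(OC)c1C(=O)OC
F3 | step 8 | methyl 4-(benzyloxy)-2-{[5-(benzyloxy)-2-({2,4-bis(benzyloxy)-3-[2,4-bis(benzyloxy)-6-methylbenzoyl]-6-methoxyphenyl}methyl)-3-methoxyphenoxy]methyl}-6-methoxybenzoate | COc1cc(OCc2ccccc2)c(C(=O)c2c(C)cc(OCc3ccccc3)cc2OCc2ccccc2)c(OCc2ccccc2)c1Cc1c(OC)cc(OCc2ccccc2)cc1OCc1cc(OCc2ccccc2)cc(OC)c1C(=O)OC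
F4 | step 8 | 4-(benzyloxy)-2-{[5-(benzyloxy)-2-({2,4-bis(benzyloxy)-3-[2,4-bis(benzyloxy)-6-methylbenzoyl]-6-methoxyphenyl}methyl)-3-methoxyphenoxy]methyl}-6-methoxybenzoic acid | COc1cc(OCc2ccccc2)c(C(=O)c2c(C)cc(OCc3ccccc3)cc2OCc2ccccc2)c(OCc2ccccc2)c1Cc1c(OC)cc(OCc2ccccc2)cc1OCc1cc(OCc2ccccc2)cc(OC)c1C(=O)O
F5 | step 8 | 1,8-bis(benzyloxy)-4-({2,4-bis(benzyloxy)-3-[2,4-bis(benzyloxy)-6-methylbenzoyl]-6-methoxyphenyl}methyl)-3,10-dimethoxydibenzo[b,e]oxepin-11(6H)-one | COc1cc(OCc2ccccc2)c(C(=O)c2c(C)cc(OCc3ccccc3)cc2OCc2ccccc2)c(OCc2ccccc2)c1Cc1c(OC)cc(OCc3ccccc3)c2c1OCc1cc(OCc3ccccc3)cc(OC)c1C2=O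
F6 | step 15 | [2,4-bis(benzyloxy)-6-methylphenyl](3-bromo-2,6-dihydroxy-4-methoxyphenyl)methanone | COc1cc(O)c(C(=O)c2c(C)cc(OCc3ccccc3)cc2OCc2ccccc2)c(O)c1Br
F7 | step 15 | 4-({3-[2,4-bis(benzyloxy)-6-methylbenzoyl]-5-bromo-2,4-dihydroxy-6-methoxyphenyl}methyl)-1,8-bis(benzyloxy)-3,10-dimethoxydibenzo[b,e]oxepin-11(6H)-one | COc1c(Br)c(O)c(C(=O)c2c(C)cc(OCc3ccccc3)cc2OCc2ccccc2)c(O)c1Cc1c(OC)cc(OCc2ccccc2)c2c1OCc1cc(OCc3ccccc3)cc(OC)c1C2=O
F8 | step 16 | (2,4-dihydroxy-6-methylphenyl)[2,6-dihydroxy-3-({2,4-dihydroxy-3-[4-hydroxy-2-(iodomethyl)-6-methoxybenzoyl]-6-methoxyphenyl}methyl)-4-methoxyphenyl]methanone | COc1cc(O)c(C(=O)c2c(C)cc(O)cc2O)c(O)c1Cc1c(OC)cc(O)c(C(=O)c2c(CI)cc(O)cc2OC)c1O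
F0 | step 7 | none | none
A1 | alternative 1 | 1-[2,6-bis(benzyloxy)-4-methoxyphenyl]butane-1,3-dione | CC(=O)CC(=O)c1c(OCc2ccccc2)cc(OC)cc1OCc1ccccc1
A2 | alternative 1 | ethyl (E)-but-2-enoate (ethyl crotonate) | C/C=C/C(=O)OCC
A3 | alternative 1 | 4-[2,6-bis(benzyloxy)-4-methoxybenzoyl]-5-methylcyclohexane-1,3-dione (mixture of stereoisomers) | CC1CC(=O)CC(=O)C1C(=O)c1c(OCc2ccccc2)cc(OC)cc1OCc1ccccc1
A4 | alternative 2 | 6-{2-[2,4-bis(benzyloxy)-6-methylphenyl]-2-oxoethyl}-4-hydroxy-2H-pyran-2-one | O=C(Cc1cc(O)cc(=O)o1)c1c(C)cc(OCc2ccccc2)cc1OCc1ccccc1
A5 | alternative 2 | magnesium methoxide, Mg(OMe)2 | [Mg+2].[O-]C.[O-]C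
A6 | alternative 2 | methyl 7-[2,4-bis(benzyloxy)-6-methylphenyl]-3,5,7-trioxoheptanoate | COC(=O)CC(=O)CC(=O)CC(=O)c1c(C)cc(OCc2ccccc2)cc1OCc1ccccc1
A7 | alternative 2 | [2,4-bis(benzyloxy)-6-methylphenyl](2,4,6-trihydroxyphenyl)methanone | Oc1cc(O)c(C(=O)c2c(C)cc(OCc3ccccc3)cc2OCc2ccccc2)c(O)c1
A8 | alternative 3 | rac-4-({2,4-bis(benzyloxy)-3-[2,4-bis(benzyloxy)-6-methylbenzoyl]-6-methoxyphenyl}methyl)-3-methoxycyclobut-2-en-1-one (racemate) | COC1=CC(=O)C1Cc1c(OC)cc(OCc2ccccc2)c(C(=O)c2c(C)cc(OCc3ccccc3)cc2OCc2ccccc2)c1OCc1ccccc1
A9 | alternative 3 | (triisopropylsilyloxy)acetylene | C#CO[Si](C(C)C)(C(C)C)C(C)C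
A10 | alternative 3 | 2-({2,4-bis(benzyloxy)-3-[2,4-bis(benzyloxy)-6-methylbenzoyl]-6-methoxyphenyl}methyl)-3-methoxy-5-[(triisopropylsilyl)oxy]phenol | Oc1cc(O[Si](C(C)C)(C(C)C)C(C)C)cc(OC)c1Cc1c(OC)cc(OCc2ccccc2)c(C(=O)c2c(C)cc(OCc3ccccc3)cc2OCc2ccccc2)c1OCc1ccccc1
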